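## Retrosynthetic overview

- Structural feature: on ring B, the side-chain carbon C1′ on quaternary C5 and the oxygen on C8 are cis and 1,4 to each other. They are read as the two ends of one C(=O)–O bridge, that is, of a 2-pyrone cycloadduct.
- Key disconnection C5–C4a / C8–C8a: a 3-methyl-2-pyrone that already carries the C6 chlorine at its C4 adds to an (E)-2-methylhept-2-enal. This gives ring B as a 2-oxabicyclo[2.2.2]octenone and sets C5, C4a, C8a and C8 together.
- After it: the vinyl chloride is reduced from the lactone face (C6), the bridge is cut by lactol olefination, and C1′ is homologated to an allyl group.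
- Ring A is closed second by Dieckmann condensation (C2 onto C1). Enol triflate formylation and deconjugation then give C1–CHO and C2=C3.
- The tertiary allylic alcohol is added last by cross-metathesis. Ring order: B (with the temporary lactone ring), then A.

Key step: step 7

Remark on notation: target numbering (C1–C8a, side chain C1′–C4′) is used for all intermediates. β is the ring-B face that carries O–C8 and C1′; α is the face that carries both methyl groups and chlorine.

Assumption: the (R)-prolinol-derived catalyst is taken to leave the C2-Si/C3-Re face of the bound enal open. If the sense is opposite, its equally available mirror image is used.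

## Route

Step 1
Reactants: 1 methylmalonic acid
Product: 2 methylmalonyl dichloride
Conditions: SOCl2, DMF (cat.), 45 °C
Reagents that add atoms: thionyl chloride, O=S(Cl)Cl
Why: Acyl chloride formation with SOCl2 under DMF catalysis is the standard preparation of substituted malonyl dichlorides, and the mild bath temperature should keep decarboxylation in check.

Step 2
Reactants: 2 methylmalonyl dichloride; 3 trimethyl(vinyloxy)silane
Product: 4 4-hydroxy-3-methyl-2H-pyran-2-one
Conditions: Et2O, −78 °C → rt
Reagents that add atoms: none
Why: This is the known 4-hydroxy-2-pyrone synthesis from silyl enol ethers and malonyl dichlorides, in which C-acylation of 3 gives a formyl ketone acid chloride whose enol oxygen closes onto the second acyl chloride, and the acetaldehyde-derived enol ether leaves pyrone C5 and C6 unsubstituted.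

Step 3
Reactants: 4 4-hydroxy-3-methyl-2H-pyran-2-one
Product: 5 4-chloro-3-methyl-2H-pyran-2-one
Conditions: POCl3 (neat), 90 °C
Reagents that add atoms: phosphoryl chloride, O=P(Cl)(Cl)Cl
Why: Deoxychlorination of the vinylogous acid (addition–elimination at C4 via the dichlorophosphate) is the usual way from 4-hydroxy-2-pyrones to 4-chloro-2-pyrones.

Step 4
Reactants: 6 pentane-1,5-diol
Product: 7 5-(tert-butyldimethylsilyloxy)pentan-1-ol
Conditions: TBSCl (1 equiv), imidazole, 6 (3 equiv), THF, 0 °C → rt
Reagents that add atoms: tert-butyldimethylsilyl chloride, CC(C)(C)[Si](C)(C)Cl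
Why: Statistical monosilylation with the diol in excess should give mainly the mono-TBS ether, and unreacted diol washes out with water.

Step 5
Reactants: 7 5-(tert-butyldimethylsilyloxy)pentan-1-ol
Product: 8 5-(tert-butyldimethylsilyloxy)pentanal
Conditions: TEMPO (10 mol %), PhI(OAc)2, CH2Cl2, rt
Reagents that add atoms: none
Why: TEMPO-catalysed oxidation with PhI(OAc)2 stops at the aldehyde and does not touch the silyl ether.

Step 6
Reactants: 8 5-(tert-butyldimethylsilyloxy)pentanal; 9 2-(triphenylphosphoranylidene)propanal
Product: 10 (E)-7-(tert-butyldimethylsilyloxy)-2-methylhept-2-enal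
Conditions: toluene, 90 °C
Reagents that add atoms: none
Why: Wittig olefination with the stabilised α-methyl ylide should give the E-trisubstituted enal, the geometry that later becomes the trans ring fusion.

Step 7
Reactants: 5 4-chloro-3-methyl-2H-pyran-2-one; 10 (E)-7-(tert-butyldimethylsilyloxy)-2-methylhept-2-enal
Product: 11 (1S,4R,5R,6R)-8-chloro-5-[4-(tert-butyldimethylsilyloxy)butyl]-4,6-dimethyl-3-oxo-2-oxabicyclo[2.2.2]oct-7-ene-6-carbaldehyde (formyl exo, syn to the O–C(=O) bridge; C8a methyl and C4 chain endo, syn to the chloroalkene bridge)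
Conditions: (R)-B-(o-tolyl)-α,α-diphenylprolinol oxazaborolidine·Tf2NH (20 mol %), 5 (2.5 equiv), CH2Cl2 (1 M), −40 → 0 °C
Reagents that add atoms: none
Why: Proposed new method: the N-protonated oxazaborolidine binds the formyl oxygen of 10 (B–O bond plus formyl C–H···O contact) and the pyrone adds as the 4π partner in a concerted, strongly asynchronous normal-demand [4+2], pyrone C3 bonding to the enal β-carbon (C5–C4a) ahead of pyrone C6 to the α-carbon (C8–C8a), and at these temperatures the adduct should keep its CO2 bridge. The closest known reactions are the thermal, high-pressure and Lewis-acid cycloadditions of 2-pyrones and halo-2-pyrones with acrolein, acrylates and methacrylates to 2-oxabicyclo[2.2.2]octenones and the oxazaborolidinium-catalysed additions of α-methyl enals to carbocyclic dienes, whereas a trisubstituted enal on a pyrone with formation of two quaternary carbons has not been shown. Ring B (C5–C6–C7–C8–C8a–C4a, a boat cyclohexene) and the second new six-membered ring (C5–C4a–C8a–C8–O–C1′) are both closed in the one intermolecular suprafacial–suprafacial cycloaddition, the former pyrone ring remaining as the third face of the bicycle. C5 and C8 are tied cis by the bridge because the diene reacts on one face, C4a and C8a keep the E geometry of 10 (C4 chain cis to the C8a methyl), their relation to the bridge comes from the formyl-exo topology that α-methyl enals prefer under this catalysis (methyl and chain under pyrone C4–C5, the bulky catalyst-bound formyl under the O1–C2 edge), and the absolute sense comes from the catalyst aryl group, which covers one enal face so that the diene meets the C2-Si/C3-Re face. The step needs the formyl-bearing carbon next to the oxygen bridgehead, which 2-pyrones with only a C3 substituent do not secure (3-halo-2-pyrones place the acceptor carbon of acrolein and acrylates next to C3); here the C4 chlorine directs "para" as in a 2-halobutadiene, chlorine and ring oxygen both stabilise the positive charge that builds at C4 and C6 when C3 attacks, and the other orientation would join two fully substituted carbons. The chlorine should also lower the basicity of the pyrone carbonyl and so limit competitive binding of the catalyst, and it is the C6 chlorine of the target.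

Step 8
Reactants: 11 bicyclic lactone aldehyde
Product: 12 dimethyl acetal of 11 (C1 as CH(OMe)2, all centres as in 11)
Conditions: MeOSiMe3 (3 equiv), TMSOTf (5 mol %), CH2Cl2, −78 → −30 °C
Reagents that add atoms: methoxytrimethylsilane, CO[Si](C)(C)C
Why: Silyl-triflate-catalysed acetalisation with an alkoxysilane (Noyori conditions) masks the neopentyl aldehyde under aprotic conditions at low temperature, so lactone, vinyl chloride and primary silyl ether are left alone and C1 stays distinguishable from C1′.

Step 9
Reactants: 12 chloroalkene lactone acetal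
Product: 13 saturated chloro lactone acetal (C6–Cl α, endo toward the C4a–C8a bridge, 6S)
Conditions: Mn(dpm)3 (10 mol %), PhSiH3, t-BuOOH, i-PrOH, 22 °C
Reagents that add atoms: none
Why: Hydrogen-atom-transfer hydrogenation, known to turn haloalkenes into alkyl halides without hydrogenolysis, should add H to C7 to give the α-chloro radical at C6, which takes its second hydrogen from the open lactone side because the other side is covered by the endo C4 chain, so chlorine ends α.

Step 10
Reactants: 13 saturated chloro lactone acetal
Product: 14 bridged lactol (C1′ epimers)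
Conditions: i-Bu2AlH (1.2 equiv), CH2Cl2, −78 °C; aq. potassium sodium tartrate
Reagents that add atoms: none
Why: Partial reduction of a lactone with i-Bu2AlH at −78 °C stops at the aluminium lactolate, and acetal, alkyl chloride and silyl ether are inert to it.

Step 11
Reactants: 14 bridged lactol
Product: 15 ring-B cyclohexanol: C8 β-OH; C8a α-Me, β-CH(OMe)2; C4a α-(CH2)4OTBS; C5 α-Me, β-CH=CHOMe (E/Z); C6 α-Cl
Conditions: (methoxymethyl)triphenylphosphonium chloride, NaN(SiMe3)2 (4 equiv each), THF, −78 → 0 °C
Reagents that add atoms: (methoxymethyl)triphenylphosphonium chloride, COC[P+](c1ccccc1)(c1ccccc1)c1ccccc1.[Cl-]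
Why: Wittig olefination of a lactol through its open hydroxy aldehyde form cuts the bridge for good and adds C2′, and short contact at or below 0 °C should keep the C8 alkoxide from Grob fragmentation toward C6–Cl.

Step 12
Reactants: 15 enol ether alcohol
Product: 16 C8 β-OTBS ether of 15
Conditions: TBSOTf (1.3 equiv), 2,6-lutidine, CH2Cl2, −78 → −20 °C
Reagents that add atoms: tert-butyldimethylsilyl triflate, CC(C)(C)[Si](C)(C)OS(=O)(=O)C(F)(F)F
Why: Silylation with the silyl triflate and a hindered pyridine base reaches the hindered neopentyl alcohol without forming an alkoxide, and the low temperature and small excess should spare acetal and enol ether.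

Step 13
Reactants: 16 bis-silyl enol ether
Product: 18 C5 β-(2-oxoethyl) aldehyde (C1′H2–C2′HO; ring centres unchanged), via organomercurial aldehyde 17 (not isolated)
Conditions: Hg(OAc)2, THF/H2O (10:1), 0 °C; then aq. KI
Reagents that add atoms: water, O; Hg(OAc)2, CC(=O)O[Hg]OC(C)=O (its atoms stay only in 17)
Why: Oxymercuration of the electron-rich enol ether followed by iodide-assisted protodemercuration amounts to a near-neutral enol ether hydrolysis that spares the dimethyl acetal and both silyl ethers, which aqueous mineral acid would not.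

Step 14
Reactants: 18 C5 β-(2-oxoethyl) aldehyde
Product: 19 C5 β-allyl compound (C1′H2–C2′H=C3′H2)
Conditions: methyltriphenylphosphonium bromide, KOt-Bu, THF, 0 °C
Reagents that add atoms: methyltriphenylphosphonium bromide, C[P+](c1ccccc1)(c1ccccc1)c1ccccc1.[Br-]
Why: Wittig methylenation of the unhindered CH2–CHO group is fast and puts C1′ as the CH2 between C5 and the future side-chain alkene.

Step 15
Reactants: 19 C5 β-allyl compound
Product: 20 hydroxy aldehyde (C1 formyl free, chain-end CH2OH free, C8 β-OTBS kept)
Conditions: AcOH/THF/H2O (3:1:1), rt → 40 °C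
Reagents that add atoms: water, O
Why: Aqueous acetic acid solvolyses primary TBS ethers and dimethyl acetals but should leave the hindered secondary TBS ether next to quaternary C8a.

Step 16
Reactants: 20 hydroxy aldehyde
Product: 22 diacid (C1 and chain-end CO2H), via dialdehyde 21 (not isolated)
Conditions: TEMPO (10 mol %), PhI(OAc)2, CH2Cl2, rt; then NaClO2, NaH2PO4, 2-methyl-2-butene, t-BuOH/H2O, rt
Reagents that add atoms: sodium chlorite, [Na+].[O-]Cl=O
Why: One-pot TEMPO oxidation and Pinnick oxidation bring both termini to the acid level, and the alkene scavenger takes up HOCl so that the allyl group is not chlorinated.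

Step 17
Reactants: 22 diacid
Product: 23 dimethyl ester
Conditions: MeI, K2CO3, DMF, rt
Reagents that add atoms: iodomethane, CI
Why: Carboxylate O-alkylation (SN2 on MeI) also esterifies the hindered C1 acid, because the new bond is made at oxygen and not at the crowded carbonyl carbon.

Step 18
Reactants: 23 dimethyl ester
Product: 24 trans-decalin β-keto ester (C1 ketone, C2–CO2Me as keto/enol mixture; 4a β-H, 8a α-Me)
Conditions: KOt-Bu (2.5 equiv), THF, 0 °C → rt; AcOH quench
Reagents that add atoms: none
Why: In this Dieckmann condensation only the chain ester has α-hydrogens (C2) and the C1 ester on quaternary C8a can act only as acceptor, so 6-exo closure between the two equatorial arms should give ring A with the trans fusion already fixed at C4a and C8a, driven by formation of the stabilised enolate.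

Step 19
Reactants: 24 β-keto ester
Product: 25 C1 enol triflate (C1=C2)
Conditions: Tf2O, i-Pr2NEt, CH2Cl2, −78 → 0 °C
Reagents that add atoms: triflic anhydride, O=S(=O)(OS(=O)(=O)C(F)(F)F)C(F)(F)F
Why: O-sulfonylation of the enolised β-keto ester is the standard route to β-triflyloxy enoates, and the ring allows only one alkene geometry.

Step 20
Reactants: 25 C1 enol triflate
Product: 26 methyl 1-formyl-1-ene-2-carboxylate (C1=C2 tetrasubstituted)
Conditions: Pd(PPh3)4 (10 mol %), LiCl, CO (3 atm), Bu3SnH (syringe pump), THF, 50 °C
Reagents that add atoms: carbon monoxide, [C-]#[O+]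
Why: Palladium-catalysed reductive carbonylation of a vinyl triflate (oxidative addition, CO insertion, hydride transfer from tin) adds the formyl carbon, slow addition of the hydride under CO pressure limits direct reduction, and the secondary alkyl chloride does not add to zerovalent palladium under these conditions.

Step 21
Reactants: 26 conjugated formyl ester
Product: 28 β,γ-unsaturated aldehyde (C2=C3; C1 α-CHO equatorial and β-H; 1R), via potassium dienolate 27 (not isolated)
Conditions: KOt-Bu (1.2 equiv), THF, −78 °C; then AcOH, −78 °C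
Reagents that add atoms: none
Why: In this deconjugative protonation, removal of a C3 hydrogen (the only acidic C–H) gives the extended enolate and kinetic protonation at its α-carbon C1 moves the alkene to C2=C3 in conjugation with the ester, the proton entering axially on the β face opposite the angular methyl so that the formyl group becomes equatorial, which is also the more stable epimer of this epimerisable centre.

Step 22
Reactants: 28 silyl-protected β,γ-unsaturated aldehyde
Product: 29 C8 β-alcohol with C5 β-allyl group
Conditions: HF·pyridine, THF, 0 °C → rt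
Reagents that add atoms: none
Why: Fluoride desilylation under acidic conditions frees the hindered alcohol without forming an alkoxide, which could fragment toward C6–Cl or isomerise C1.

Step 23
Reactants: 29 C5 β-allyl alcohol; 30 2-methylbut-3-en-2-ol
Product: 31 target, methyl (1R,4aR,5S,6S,8S,8aS)-6-chloro-1-formyl-8-hydroxy-5-[(E)-4-hydroxy-4-methylpent-2-en-1-yl]-5,8a-dimethyl-1,4,4a,5,6,7,8,8a-octahydronaphthalene-2-carboxylate
Conditions: 30 (10 equiv), second-generation Hoveyda–Grubbs catalyst (5 mol %), CH2Cl2, 40 °C
Reagents that add atoms: none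
Why: Olefin cross-metathesis of a terminal allyl group with an excess of the bulky tertiary allylic alcohol should give the E-disubstituted alkene, while the trisubstituted electron-poor C2=C3 alkene, aldehyde, alcohol and chloride are not engaged.

## Compound list

1 | methylmalonic acid | CC(C(=O)O)C(=O)O | starting material
2 | methylmalonyl dichloride | CC(C(=O)Cl)C(=O)Cl | intermediate
3 | trimethyl(vinyloxy)silane | C=CO[Si](C)(C)C | starting material
4 | 4-hydroxy-3-methyl-2H-pyran-2-one | CC1=C(O)C=COC1=O | intermediate
5 | 4-chloro-3-methyl-2H-pyran-2-one | CC1=C(Cl)C=COC1=O | intermediate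
6 | pentane-1,5-diol | OCCCCCO | starting material
7 | 5-(tert-butyldimethylsilyloxy)pentan-1-ol | OCCCCCO[Si](C)(C)C(C)(C)C | intermediate
8 | 5-(tert-butyldimethylsilyloxy)pentanal | O=CCCCCO[Si](C)(C)C(C)(C)C | intermediate
9 | 2-(triphenylphosphoranylidene)propanal | CC(C=O)=P(c1ccccc1)(c1ccccc1)c1ccccc1 | starting material
10 | (E)-7-(tert-butyldimethylsilyloxy)-2-methylhept-2-enal | O=C/C(C)=C/CCCCO[Si](C)(C)C(C)(C)C | intermediate
11 | bicyclic lactone aldehyde, formyl exo, (1S,4R,5R,6R) | O=C[C@]1(C)[C@@H](CCCCO[Si](C)(C)C(C)(C)C)[C@@]2(C)C(Cl)=C[C@@H]1OC2=O | intermediate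
12 | dimethyl acetal of 11 | COC(OC)[C@]1(C)[C@@H](CCCCO[Si](C)(C)C(C)(C)C)[C@@]2(C)C(Cl)=C[C@@H]1OC2=O | intermediate
13 | saturated chloro lactone acetal, C6–Cl α | COC(OC)[C@]1(C)[C@@H](CCCCO[Si](C)(C)C(C)(C)C)[C@@]2(C)[C@@H](Cl)C[C@@H]1OC2=O | intermediate
14 | bridged lactol, C1′ epimers | COC(OC)[C@]1(C)[C@@H](CCCCO[Si](C)(C)C(C)(C)C)[C@@]2(C)[C@@H](Cl)C[C@@H]1OC2O | intermediate
15 | ring-B cyclohexanol with C5 β-(2-methoxyvinyl) group, E/Z | COC(OC)[C@]1(C)[C@@H](CCCCO[Si](C)(C)C(C)(C)C)[C@](C)(C=COC)[C@@H](Cl)C[C@@H]1O | intermediate
16 | C8 β-OTBS ether of 15 | COC(OC)[C@]1(C)[C@@H](CCCCO[Si](C)(C)C(C)(C)C)[C@](C)(C=COC)[C@@H](Cl)C[C@@H]1O[Si](C)(C)C(C)(C)C | intermediate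
17 | C1′-acetoxymercurio aldehyde, C1′ epimers | COC(OC)[C@]1(C)[C@@H](CCCCO[Si](C)(C)C(C)(C)C)[C@](C)(C(C=O)[Hg]OC(C)=O)[C@@H](Cl)C[C@@H]1O[Si](C)(C)C(C)(C)C | intermediate
18 | C5 β-(2-oxoethyl) aldehyde | COC(OC)[C@]1(C)[C@@H](CCCCO[Si](C)(C)C(C)(C)C)[C@](C)(CC=O)[C@@H](Cl)C[C@@H]1O[Si](C)(C)C(C)(C)C | intermediate
19 | C5 β-allyl compound | COC(OC)[C@]1(C)[C@@H](CCCCO[Si](C)(C)C(C)(C)C)[C@](C)(CC=C)[C@@H](Cl)C[C@@H]1O[Si](C)(C)C(C)(C)C | intermediate
20 | hydroxy aldehyde (C1 formyl, chain-end CH2OH) | O=C[C@]1(C)[C@@H](CCCCO)[C@](C)(CC=C)[C@@H](Cl)C[C@@H]1O[Si](C)(C)C(C)(C)C | intermediate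
21 | dialdehyde | O=C[C@]1(C)[C@@H](CCCC=O)[C@](C)(CC=C)[C@@H](Cl)C[C@@H]1O[Si](C)(C)C(C)(C)C | intermediate
22 | diacid | OC(=O)[C@]1(C)[C@@H](CCCC(=O)O)[C@](C)(CC=C)[C@@H](Cl)C[C@@H]1O[Si](C)(C)C(C)(C)C | intermediate
23 | dimethyl ester | COC(=O)[C@]1(C)[C@@H](CCCC(=O)OC)[C@](C)(CC=C)[C@@H](Cl)C[C@@H]1O[Si](C)(C)C(C)(C)C | intermediate
24 | trans-decalin β-keto ester, C2 epimers/enol | COC(=O)C1CC[C@H]2[C@](C)(CC=C)[C@@H](Cl)C[C@H](O[Si](C)(C)C(C)(C)C)[C@]2(C)C1=O | intermediate
25 | C1 enol triflate | COC(=O)C=1CC[C@H]2[C@](C)(CC=C)[C@@H](Cl)C[C@H](O[Si](C)(C)C(C)(C)C)[C@]2(C)C=1OS(=O)(=O)C(F)(F)F | intermediate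
26 | conjugated 1-formyl-1-ene-2-carboxylate | COC(=O)C=1CC[C@H]2[C@](C)(CC=C)[C@@H](Cl)C[C@H](O[Si](C)(C)C(C)(C)C)[C@]2(C)C=1C=O | intermediate
27 | potassium dienolate of 26 | COC(=O)C1=CC[C@H]2[C@](C)(CC=C)[C@@H](Cl)C[C@H](O[Si](C)(C)C(C)(C)C)[C@]2(C)C1=C[O-].[K+] | intermediate
28 | deconjugated aldehyde, 1R, C8 β-OTBS | COC(=O)C1=CC[C@H]2[C@](C)(CC=C)[C@@H](Cl)C[C@H](O[Si](C)(C)C(C)(C)C)[C@]2(C)[C@H]1C=O | intermediate
29 | C8 β-alcohol with C5 β-allyl group | COC(=O)C1=CC[C@H]2[C@](C)(CC=C)[C@@H](Cl)C[C@H](O)[C@]2(C)[C@H]1C=O | intermediate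
30 | 2-methylbut-3-en-2-ol | C=CC(C)(C)O | starting material
31 | CNP0167913.1 | COC(=O)C1=CC[C@H]2[C@](C)(C/C=C/C(C)(C)O)[C@@H](Cl)C[C@H](O)[C@]2(C)[C@H]1C=O | target

## Step count and risks

Total step count: 23. Longest linear sequence: 20 (steps 1–3 or steps 4–6, then steps 7–23).

Steps most likely to fail:

1. Step 7.
The pyrone carbonyl may compete with the enal for the boron centre, and the doubly quaternary bond set may form too slowly. Exo and facial control may also erode at the temperature that conversion demands.
The fallback sets out from 5 and 10 and comes back at 11. It replaces Lewis-acid activation by pressure and replaces catalysis by resolution.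
5 and 10 are compressed without catalyst (CH2Cl2, 12–15 kbar, 25–40 °C). This is the known way to bridged lactones from 2-pyrones and α-substituted acrylic dienophiles, with the chlorine still directing the orientation. It gives the racemic adduct F1.
Condensation with (1R,2R)-N,N′-dimethyl-1,2-diphenylethane-1,2-diamine (Et2O, 4 Å sieves, rt) gives the wanted imidazolidine F2 and the mirror-image-derived imidazolidine F3, which are separated on silica.
Brief two-phase hydrolysis of F2 (dilute aq. HCl/Et2O, 0 °C) returns enantiopure 11.

2. Step 9.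
Hydrogen may add at C6 instead of C7, with loss of chlorine from the β-chloro radical. The second hydrogen may also be delivered from the chain side.
The fallback sets out from 12 and comes back at 14. It moves the reduction behind the bridge opening and uses the C8 hydroxyl as director.
K2CO3 in MeOH (0 °C) opens the strained lactone to the chlorocyclohexenol methyl ester F4.
[Ir(cod)(PCy3)(py)]PF6 under H2 in CH2Cl2 binds the β-hydroxyl and delivers both hydrogens to the β face, giving the saturated α-chloro hydroxy ester F5.
i-Bu2AlH (2.5 equiv, CH2Cl2, −78 °C) takes the ester to the aldehyde level, which closes to lactol 14.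

3. Step 20.
Hydride may capture the vinyl- or acylpalladium species before CO insertion at the crowded C1, giving simple reduction. Palladium hydride may also isomerise the allyl group.
The fallback sets out from 25 and comes back at 26. It brings the carbon in as hydroxymethyl and adjusts the oxidation level through a furan.
Stille coupling with Bu3SnCH2OH (Pd(PPh3)4, LiCl, dioxane, 90 °C) gives an allylic alcohol that lactonises onto the neighbouring ester to the fused butenolide F6.
i-Pr3SiOTf and Et3N (CH2Cl2, 0 °C) give the 2-silyloxyfuran F7.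
Dimethyldioxirane (acetone, −78 °C) reacts far faster with the furan than with the allyl group and gives the γ-hydroxybutenolide F8, the ring tautomer of the formyl acid.
MeI and K2CO3 in DMF alkylate the open carboxylate to 26.

Further compounds
F1 | step 7 | racemic adduct (11 plus its mirror image; the mirror image is drawn) | O=C[C@@]1(C)[C@H](CCCCO[Si](C)(C)C(C)(C)C)[C@]2(C)C(Cl)=C[C@H]1OC2=O
F2 | step 7 | imidazolidine of 11 with the (1R,2R)-diamine | CN1[C@H](c2ccccc2)[C@@H](c2ccccc2)N(C)C1[C@]3(C)[C@@H](CCCCO[Si](C)(C)C(C)(C)C)[C@@]4(C)C(Cl)=C[C@@H]3OC4=O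
F3 | step 7 | imidazolidine of the mirror image of 11 with the (1R,2R)-diamine (discarded) | CN1[C@H](c2ccccc2)[C@@H](c2ccccc2)N(C)C1[C@@]3(C)[C@H](CCCCO[Si](C)(C)C(C)(C)C)[C@]4(C)C(Cl)=C[C@H]3OC4=O
F4 | step 9 | chlorocyclohexenol methyl ester (C5 β-CO2Me, C8 β-OH, C6=C7) | COC(OC)[C@]1(C)[C@@H](CCCCO[Si](C)(C)C(C)(C)C)[C@](C)(C(=O)OC)C(Cl)=C[C@@H]1O
F5 | step 9 | saturated α-chloro hydroxy ester | COC(OC)[C@]1(C)[C@@H](CCCCO[Si](C)(C)C(C)(C)C)[C@](C)(C(=O)OC)[C@@H](Cl)C[C@@H]1O
F6 | step 20 | fused butenolide (C1–CH2–O–C(=O)–C2) | O=C1OCC2=C1CC[C@H]3[C@](C)(CC=C)[C@@H](Cl)C[C@H](O[Si](C)(C)C(C)(C)C)[C@]23C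
F7 | step 20 | fused 2-(triisopropylsilyloxy)furan | CC(C)[Si](C(C)C)(C(C)C)Oc1occ2c1CC[C@H]3[C@](C)(CC=C)[C@@H](Cl)C[C@H](O[Si](C)(C)C(C)(C)C)[C@]23C
F8 | step 20 | fused γ-hydroxybutenolide, lactol epimers | O=C1OC(O)C2=C1CC[C@H]3[C@](C)(CC=C)[C@@H](Cl)C[C@H](O[Si](C)(C)C(C)(C)C)[C@]23C
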